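**Plan**

- Numbering: lactone O1, C2 (C=O), C3 (H), C4 (bearing ring A), C5, exocyclic C6 (bearing ring B); intermediates keep these numbers.
- Enabling feature: the enol-ester bond O1–C5 together with the Z C5=C6 alkene is what anti addition of a carboxyl O–H across a C5≡C6 aryl alkyne leaves behind.
- Retrosynthesis: cut the two aryl O–CH3 bonds, then O1–C5, then C4–C5 (alkenyl–alkynyl), then C4–I back to a C3≡C4 ynoate, then C2–C3, then the alkyne itself back to an aldehyde.
- Forward: one aldehyde supplies ring A and ring B; it is methylated and homologated to an arylacetylene, part of which becomes the Z β-iodo enoate. The halves are joined at C4–C5, and the butenolide, the only ring made, closes in the penultimate step.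
- Stereochemistry: no stereocentres. The Z C3=C4 geometry comes from anti hydroiodination and is kept in the coupling; the Z C5=C6 geometry comes from anti oxyargentation and protonolysis.

Key step: step 7

Remark: the phenols are carried as methyl ethers, because free 2,6-dibromophenols would consume base in steps 2, 3, 5 and 6 and could compete as nucleophiles at the silver-activated alkyne.

**Step 1**
Reactants: 1 3,5-dibromo-4-hydroxybenzaldehyde; 2 iodomethane
Product: 3 3,5-dibromo-4-methoxybenzaldehyde
Conditions: MeI, K2CO3, DMF, rt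
Reagents that add atoms: iodomethane, CI
Why: Williamson ether synthesis, in which K2CO3 fully deprotonates the acidic 2,6-dibromophenol and the phenoxide is methylated by SN2 attack on iodomethane while the aldehyde is inert.

**Step 2**
Reactants: 3 3,5-dibromo-4-methoxybenzaldehyde; 4 dimethyl (1-diazo-2-oxopropyl)phosphonate
Product: 5 1,3-dibromo-5-ethynyl-2-methoxybenzene
Conditions: 4, K2CO3, MeOH, 0 °C to rt
Reagents that add atoms: dimethyl (1-diazo-2-oxopropyl)phosphonate, CC(=O)C(=[N+]=[N-])P(=O)(OC)OC
Why: Seyferth–Gilbert homologation in the Ohira–Bestmann form, in which methanolysis of 4 gives the diazomethylphosphonate anion that adds to the non-enolisable aldehyde, and loss of dimethyl phosphate and N2 with a 1,2-hydrogen shift gives the terminal alkyne without touching the aryl bromides.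

**Step 3**
Reactants: 5 1,3-dibromo-5-ethynyl-2-methoxybenzene; 6 methyl chloroformate
Product: 8 methyl 3-(3,5-dibromo-4-methoxyphenyl)prop-2-ynoate, via lithium acetylide 7 (not isolated)
Conditions: LiN(SiMe3)2, THF, −78 °C; then ClCO2Me, −78 to 0 °C
Reagents that add atoms: methyl chloroformate, COC(=O)Cl
Why: Deprotonation of the sp C–H by a lithium amide, which avoids the halogen–lithium exchange an alkyllithium would risk, followed by C-acylation of the acetylide with the chloroformate is the standard ynoate synthesis.

**Step 4**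
Reactants: 8 methyl 3-(3,5-dibromo-4-methoxyphenyl)prop-2-ynoate
Product: 9 methyl (Z)-3-(3,5-dibromo-4-methoxyphenyl)-3-iodoprop-2-enoate
Conditions: NaI (3 equiv), AcOH, 110 °C
Reagents that add atoms: sodium iodide, [Na+].[I-]
Why: Conjugate hydroiodination of an ynoate, in which iodide adds to the β-carbon C4 and the allenoate is protonated anti to iodine, so that iodine and ester end cis (Z), the geometry that later holds the carboxyl next to the alkyne.

**Step 5**
Reactants: 9 methyl (Z)-3-(3,5-dibromo-4-methoxyphenyl)-3-iodoprop-2-enoate; 5 1,3-dibromo-5-ethynyl-2-methoxybenzene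
Product: 10 methyl (Z)-3,5-bis(3,5-dibromo-4-methoxyphenyl)pent-2-en-4-ynoate
Conditions: Pd(PPh3)2Cl2 (3 mol %), CuI (6 mol %), Et3N, degassed THF, rt
Reagents that add atoms: none
Why: Sonogashira coupling, in which zerovalent palladium inserts into the alkenyl C–I bond far faster than into the hindered aryl C–Br bonds at room temperature and the C4–C5 bond forms with retention of alkene geometry.

**Step 6**
Reactants: 10 methyl (Z)-3,5-bis(3,5-dibromo-4-methoxyphenyl)pent-2-en-4-ynoate
Product: 11 (Z)-3,5-bis(3,5-dibromo-4-methoxyphenyl)pent-2-en-4-ynoic acid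
Conditions: LiOH·H2O (3 equiv), THF/H2O, 0 °C to rt; then cold 1 M HCl to pH 3, dark
Reagents that add atoms: lithium hydroxide (its oxygen ends in the carboxyl group), [Li+].[OH-]
Why: Saponification of the methyl ester by acyl–oxygen cleavage at or below room temperature should leave the enyne, the aryl bromides and the alkene geometry untouched, and careful acidification gives the free acid.

**Step 7**
Reactants: 11 (Z)-3,5-bis(3,5-dibromo-4-methoxyphenyl)pent-2-en-4-ynoic acid
Product: 12 (Z)-5-(3,5-dibromo-4-methoxybenzylidene)-4-(3,5-dibromo-4-methoxyphenyl)furan-2(5H)-one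
Conditions: AgNO3 (10 mol %), acetone, rt, dark
Reagents that add atoms: none
Why: Monovalent silver from AgNO3 binds the C5≡C6 alkyne, the carboxyl oxygen held cis to it by the Z C3=C4 bond attacks C5 on the face opposite the metal, and the C6 vinylsilver is protonated with retention, which releases the catalyst. The closest known reaction type is the silver-catalysed cycloisomerisation of (Z)-2-en-4-ynoic acids to (Z)-5-ylidenebutenolides. The butenolide ring closes in the 5-exo-dig mode. No stereocentre is formed; the Z C5=C6 geometry follows from anti oxymetalation plus stereoretentive protodemetalation, and it is also the isomer in which ring B avoids ring A. The step needs 5-exo over 6-endo closure (the 2-pyranone) and Z over E: the carbophilic metal and the electron-poor ring B, whose methoxy group is twisted out of conjugation by two ortho bromines, keep positive charge from building at C6, so the oxygen takes the geometrically favoured C5.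

**Step 8**
Reactants: 12 (Z)-5-(3,5-dibromo-4-methoxybenzylidene)-4-(3,5-dibromo-4-methoxyphenyl)furan-2(5H)-one
Product: 14 rubrolide A, via bis(dibromoboryl) ether 13 (not isolated)
Conditions: BBr3 (6 equiv), CH2Cl2, −78 °C to rt; then ice/H2O
Reagents that add atoms: none
Why: Lewis-acid ether cleavage, in which BBr3 coordinates each methoxy oxygen, bromide removes the methyl group by SN2 and aqueous work-up hydrolyses the aryloxyborane, conditions that the enol lactone and the exocyclic alkene of ylidenebutenolides normally tolerate.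

**Compound list**

1 | 3,5-dibromo-4-hydroxybenzaldehyde | O=Cc1cc(Br)c(O)c(Br)c1 | starting material
2 | iodomethane | CI | starting material
3 | 3,5-dibromo-4-methoxybenzaldehyde | COc1c(Br)cc(C=O)cc1Br | intermediate
4 | dimethyl (1-diazo-2-oxopropyl)phosphonate | CC(=O)C(=[N+]=[N-])P(=O)(OC)OC | starting material
5 | 1,3-dibromo-5-ethynyl-2-methoxybenzene | C#Cc1cc(Br)c(OC)c(Br)c1 | intermediate
6 | methyl chloroformate | COC(=O)Cl | starting material
7 | [(3,5-dibromo-4-methoxyphenyl)ethynyl]lithium | [Li]C#Cc1cc(Br)c(OC)c(Br)c1 | intermediate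
8 | methyl 3-(3,5-dibromo-4-methoxyphenyl)prop-2-ynoate | COC(=O)C#Cc1cc(Br)c(OC)c(Br)c1 | intermediate
9 | methyl (Z)-3-(3,5-dibromo-4-methoxyphenyl)-3-iodoprop-2-enoate | COC(=O)/C=C(\I)c1cc(Br)c(OC)c(Br)c1 | intermediate
10 | methyl (Z)-3,5-bis(3,5-dibromo-4-methoxyphenyl)pent-2-en-4-ynoate | COC(=O)/C=C(/c1cc(Br)c(OC)c(Br)c1)C#Cc1cc(Br)c(OC)c(Br)c1 | intermediate
11 | (Z)-3,5-bis(3,5-dibromo-4-methoxyphenyl)pent-2-en-4-ynoic acid | OC(=O)/C=C(/c1cc(Br)c(OC)c(Br)c1)C#Cc1cc(Br)c(OC)c(Br)c1 | intermediate
12 | (Z)-5-(3,5-dibromo-4-methoxybenzylidene)-4-(3,5-dibromo-4-methoxyphenyl)furan-2(5H)-one | O=C1C=C(c2cc(Br)c(OC)c(Br)c2)/C(=C/c2cc(Br)c(OC)c(Br)c2)O1 | intermediate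
13 | (Z)-5-{3,5-dibromo-4-[(dibromoboranyl)oxy]benzylidene}-4-{3,5-dibromo-4-[(dibromoboranyl)oxy]phenyl}furan-2(5H)-one | O=C1C=C(c2cc(Br)c(OB(Br)Br)c(Br)c2)/C(=C/c2cc(Br)c(OB(Br)Br)c(Br)c2)O1 | intermediate
14 | rubrolide A, (Z)-5-(3,5-dibromo-4-hydroxybenzylidene)-4-(3,5-dibromo-4-hydroxyphenyl)furan-2(5H)-one | O=C1C=C(c2cc(Br)c(O)c(Br)c2)/C(=C/c2cc(Br)c(O)c(Br)c2)O1 | target

**Step count**

Total steps: 8. Longest linear sequence: 8 steps (1 to 14); alkyne 5 enters twice, in steps 3 and 5.

**Steps most likely to fail**

Step 7. The carboxyl oxygen may close onto C6 in the 6-endo-dig mode, or the vinylsilver may be protonated slowly enough for the alkene geometry to erode. The fallback builds C5=C6 by condensation on a preformed butenolide; it sets out from iodide 9 and aldehyde 3 and comes back at 12. Stille coupling of 9 with (tributylstannyl)methanol under Pd(PPh3)4 in dioxane at 90 °C should give methyl (Z)-3-(3,5-dibromo-4-methoxyphenyl)-4-hydroxybut-2-enoate F1, whose cis hydroxymethyl and ester groups lactonise in the flask to 4-(3,5-dibromo-4-methoxyphenyl)furan-2(5H)-one F2. Treatment of F2 and 3 with TBSOTf and i-Pr2NEt in CH2Cl2 should pass through tert-butyl{[4-(3,5-dibromo-4-methoxyphenyl)furan-2-yl]oxy}dimethylsilane F3, which adds to the aldehyde at C5 in a vinylogous Mukaiyama aldol reaction to give 5-[{[tert-butyl(dimethyl)silyl]oxy}(3,5-dibromo-4-methoxyphenyl)methyl]-4-(3,5-dibromo-4-methoxyphenyl)furan-2(5H)-one F4 as a diastereomer mixture. DBU added to the same flask should eliminate silanol by an E1cB path to give 12, the Z isomer being the one in which ring B avoids ring A.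

Step 4. Iodide addition to the aryl-conjugated ynoate may stay incomplete at temperatures the substrate tolerates, and acid may equilibrate the β-iodo enoate towards the isomer with the ester trans to the future alkyne. The fallback replaces the alkenyl iodide by an enol triflate made from a β-keto ester; it sets out from aldehyde 3 and comes back at 10. Roskamp homologation of 3 with methyl diazoacetate and catalytic SnCl2 in CH2Cl2 should give methyl 3-(3,5-dibromo-4-methoxyphenyl)-3-oxopropanoate F5. Triflation of its chelated lithium enolate with Tf2O and aqueous LiOH in toluene should give methyl (Z)-3-(3,5-dibromo-4-methoxyphenyl)-3-{[(trifluoromethyl)sulfonyl]oxy}prop-2-enoate F6, with triflate and ester cis. Sonogashira coupling of F6 with alkyne 5 under the conditions of step 5 then gives 10.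

Step 5. Copper-mediated oxidative dimerisation may consume alkyne 5, and slow insertion of palladium into aryl C–Br bonds may give oligomers. The fallback is a copper-free Negishi alkynylation with a preformed organozinc; it sets out from lithium acetylide 7 (made from 5 as in step 3) and iodide 9 and comes back at 10. Transmetalation of 7 with ZnBr2 in THF should give [(3,5-dibromo-4-methoxyphenyl)ethynyl]zinc bromide F7, which couples with 9 under Pd(PPh3)4 catalysis at rt to give 10 with no free alkyne or copper acetylide present.

**Further compounds**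

F1 | step 7 | methyl (Z)-3-(3,5-dibromo-4-methoxyphenyl)-4-hydroxybut-2-enoate | COC(=O)/C=C(\CO)c1cc(Br)c(OC)c(Br)c1
F2 | step 7 | 4-(3,5-dibromo-4-methoxyphenyl)furan-2(5H)-one | O=C1C=C(c2cc(Br)c(OC)c(Br)c2)CO1
F3 | step 7 | tert-butyl{[4-(3,5-dibromo-4-methoxyphenyl)furan-2-yl]oxy}dimethylsilane | CC(C)(C)[Si](C)(C)Oc1cc(-c2cc(Br)c(OC)c(Br)c2)co1
F4 | step 7 | 5-[{[tert-butyl(dimethyl)silyl]oxy}(3,5-dibromo-4-methoxyphenyl)methyl]-4-(3,5-dibromo-4-methoxyphenyl)furan-2(5H)-one (diastereomer mixture, configuration not set) | O=C1C=C(c2cc(Br)c(OC)c(Br)c2)C(C(O[Si](C)(C)C(C)(C)C)c2cc(Br)c(OC)c(Br)c2)O1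
F5 | step 4 | methyl 3-(3,5-dibromo-4-methoxyphenyl)-3-oxopropanoate | COC(=O)CC(=O)c1cc(Br)c(OC)c(Br)c1
F6 | step 4 | methyl (Z)-3-(3,5-dibromo-4-methoxyphenyl)-3-{[(trifluoromethyl)sulfonyl]oxy}prop-2-enoate | COC(=O)/C=C(\OS(=O)(=O)C(F)(F)F)c1cc(Br)c(OC)c(Br)c1
F7 | step 5 | [(3,5-dibromo-4-methoxyphenyl)ethynyl]zinc bromide | Br[Zn]C#Cc1cc(Br)c(OC)c(Br)c1
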